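**Retrosynthetic overview**

1. Ring B is the phenol ring, numbered C1' (ether O), C2' (OH), C3' (Br), C4' (H), C5' (Br), C6' (OMe); ring A is the 3,5-dibromo-2-methoxyphenoxy ring. The last disconnection removes the C3'–Br and C5'–Br bonds, which lie ortho and para to C2'–OH.
2. The strategy rests on the contiguous C2'–OH / C1'–OAr / C6'–OMe triad of ring B. It maps onto a 2-aryloxy-1,3-dimethoxy-1-silyloxybutadiene (C2', C1', C6', C5'), with C3'–C4' supplied by phenyl vinyl sulfoxide as an acetylene equivalent; the [4+2] forms C2'–C3' and C4'–C5'.
3. The diene comes from methyl 2-aryloxyacetoacetate by enol ether formation and γ-deprotonation/O-silylation. The diaryl-ether C–O bond is made earlier as an alkyl aryl ether, from 3,5-dibromo-2-methoxyphenol and methyl 2-chloroacetoacetate.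
4. Ring A is bought fully brominated as 3,5-dibromosalicylaldehyde (O-methylation, Baeyer–Villiger). Ring order: A purchased, B built in step 6.

Key step: step 6

Remark: the target has no stereocentre and no configurationally stable axis, so the compound as drawn is the single species required. Intermediates 6, 7 and 12 are racemic and their stereocentres are erased later. Compounds 8 and 10 are drawn as one geometric isomer each, but either isomer would converge on the same product.

**Route**

Step 1
Reactants: 1 3,5-dibromosalicylaldehyde
Product: 2 3,5-dibromo-2-methoxybenzaldehyde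
Conditions: MeI, K2CO3, DMF, rt
Reagents that add atoms: iodomethane, CI
Why: Williamson O-methylation of the acidic salicylaldehyde phenoxide, which can only react on oxygen because both ortho positions and the para position are substituted.

Step 2
Reactants: 2 3,5-dibromo-2-methoxybenzaldehyde
Product: 4 3,5-dibromo-2-methoxyphenol, via aryl formate 3 (not isolated)
Conditions: mCPBA, CH2Cl2, 40 °C; then K2CO3 (cat.), MeOH, rt
Reagents that add atoms: meta-chloroperoxybenzoic acid, O=C(OO)c1cccc(Cl)c1
Why: Baeyer–Villiger (Dakin-type) oxidation in which the ortho-methoxyaryl group should migrate in the Criegee intermediate in preference to hydride, followed by methanolysis of the formate; aryl bromides and the methyl ether are inert to the peracid.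

Step 3
Reactants: 4 3,5-dibromo-2-methoxyphenol; 5 methyl 2-chloroacetoacetate
Product: 6 methyl 2-(3,5-dibromo-2-methoxyphenoxy)-3-oxobutanoate (racemic)
Conditions: K2CO3, acetone, reflux
Reagents that add atoms: none
Why: Williamson SN2 displacement of the doubly activated α-chloride by the phenoxide, the standard entry to 2-aryloxyacetoacetates, under a carbonate base mild enough to avoid retro-Claisen cleavage.

Step 4
Reactants: 6 methyl 2-(3,5-dibromo-2-methoxyphenoxy)-3-oxobutanoate
Product: 8 methyl (2Z)-2-(3,5-dibromo-2-methoxyphenoxy)-3-methoxybut-2-enoate, via dimethyl ketal 7 (not isolated)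
Conditions: HC(OMe)3 (5 equiv), TsOH·H2O (cat.), 60 °C; then 130 °C, distil off MeOH/HCO2Me
Reagents that add atoms: trimethyl orthoformate, COC(OC)OC
Why: Acid-catalysed ketalisation of the ketone with the orthoformate and thermal loss of methanol from ketal 7 is the standard route from acetoacetates to 3-methoxybut-2-enoates and can only place the methyl on oxygen; any β,γ-unsaturated enol ether isomer would give the same dienolate in step 5.

Step 5
Reactants: 8 methyl (2Z)-2-(3,5-dibromo-2-methoxyphenoxy)-3-methoxybut-2-enoate
Product: 10 (1E)-2-(3,5-dibromo-2-methoxyphenoxy)-1,3-dimethoxy-1-(trimethylsilyloxy)buta-1,3-diene, via lithium dienolate 9 (not isolated)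
Conditions: LDA (1.05 equiv), THF, −78 °C; TMSCl, −78 → 0 °C; non-aqueous work-up (pentane, filtration), used crude
Reagents that add atoms: chlorotrimethylsilane, C[Si](C)(C)Cl
Why: Kinetic γ-deprotonation of the β-methoxy enoate (the γ-CH3 cis to the ester is the only C–H of ester-like acidity, several pK units below the ring A C–H between the bromines) gives extended enolate 9, which TMSCl silylates on oxygen, the standard preparation of Brassard-type vinylketene silyl acetals.

Step 6
Reactants: 10 (1E)-2-(3,5-dibromo-2-methoxyphenoxy)-1,3-dimethoxy-1-(trimethylsilyloxy)buta-1,3-diene; 11 phenyl vinyl sulfoxide (3 equiv)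
Product: 15 2-(3,5-dibromo-2-methoxyphenoxy)-3-methoxyphenol, via sulfinylcyclohexene cycloadduct 12 (not isolated), via cyclohexadiene silyl ketal 13 (not isolated), via cyclohexadienone 14 (not isolated)
Conditions: CaCO3, PhMe (concentrated), 90 → 110 °C, sealed tube; then 0.5 M HCl, THF, 0 °C → rt
Reagents that add atoms: none
Why: Diene 10, whose three oxygen donors raise the HOMO and place its largest coefficient on the CH2 terminus, should add the electron-poor vinyl sulfoxide 11 in a concerted normal-demand intermolecular [4+2] cycloaddition that forms C4'–C5' and C2'–C3' together and so closes ring B as a six-membered carbocycle (cycloadduct 12). The closest known reaction type is the Diels–Alder/aromatisation of Danishefsky- and Brassard-type silyloxy dienes with phenyl vinyl sulfoxide as an acetylene equivalent. At 110 °C the sulfinyl group and a C4' hydrogen should leave by thermal syn-elimination (Ei) to give 1,4-cyclohexadiene 13, and dilute acid then cleaves the mixed silyl methyl ketal at Si–O to dienone 14, which tautomerises to phenol 15. The stereocentres of 12 (sulfur, C3', C2') form without control and are all erased on aromatisation, so none has to be set. The selectivity needed is the differentiation of the two oxygens flanking C1': the ketene acetal carbon becomes C2'–OH because its silyl group is the one removed (loss of methanol from 13 leads through the aryl silyl ether to the same phenol), while the enol ether carbon keeps its methyl as C6'–OMe. The regiochemistry of addition does not matter because both dienophile carbons end as CH, and ring A with its bromines is a spectator.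

Step 7
Reactants: 15 2-(3,5-dibromo-2-methoxyphenoxy)-3-methoxyphenol
Product: 16 4,6-dibromo-2-(3,5-dibromo-2-methoxyphenoxy)-3-methoxyphenol (target)
Conditions: NBS (2.05 equiv), MeCN, 0 °C → rt
Reagents that add atoms: N-bromosuccinimide, O=C1CCC(=O)N1Br
Why: Electrophilic aromatic bromination in which C3' (ortho to OH, para to OMe) and C5' (para to OH, ortho to OMe) are the two doubly activated positions, whereas C4' is meta to both donors and ring A is deactivated by two bromines.

**Compound list**

1 | 3,5-dibromosalicylaldehyde | O=Cc1cc(Br)cc(Br)c1O | starting material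
2 | 3,5-dibromo-2-methoxybenzaldehyde | COc1c(Br)cc(Br)cc1C=O | intermediate
3 | 3,5-dibromo-2-methoxyphenyl formate (not isolated) | COc1c(Br)cc(Br)cc1OC=O | intermediate
4 | 3,5-dibromo-2-methoxyphenol | COc1c(Br)cc(Br)cc1O | intermediate
5 | methyl 2-chloroacetoacetate (racemic) | COC(=O)C(Cl)C(C)=O | starting material
6 | methyl 2-(3,5-dibromo-2-methoxyphenoxy)-3-oxobutanoate (racemic) | COC(=O)C(Oc1cc(Br)cc(Br)c1OC)C(C)=O | intermediate
7 | methyl 2-(3,5-dibromo-2-methoxyphenoxy)-3,3-dimethoxybutanoate (racemic, not isolated) | COC(=O)C(Oc1cc(Br)cc(Br)c1OC)C(C)(OC)OC | intermediate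
8 | methyl (2Z)-2-(3,5-dibromo-2-methoxyphenoxy)-3-methoxybut-2-enoate | C/C(OC)=C(/Oc1cc(Br)cc(Br)c1OC)C(=O)OC | intermediate
9 | lithium (1Z)-2-(3,5-dibromo-2-methoxyphenoxy)-1,3-dimethoxybuta-1,3-dien-1-olate (not isolated) | C=C(OC)/C(Oc1cc(Br)cc(Br)c1OC)=C(/OC)[O-].[Li+] | intermediate
10 | (1E)-2-(3,5-dibromo-2-methoxyphenoxy)-1,3-dimethoxy-1-(trimethylsilyloxy)buta-1,3-diene | C=C(OC)/C(Oc1cc(Br)cc(Br)c1OC)=C(/OC)O[Si](C)(C)C | intermediate
11 | phenyl vinyl sulfoxide (racemic) | C=CS(=O)c1ccccc1 | starting material
12 | [2-(3,5-dibromo-2-methoxyphenoxy)-1,3-dimethoxy-6-(phenylsulfinyl)cyclohex-2-en-1-yl]oxy-trimethylsilane (racemic diastereomer mixture, not isolated) | COC1=C(Oc2cc(Br)cc(Br)c2OC)C(OC)(O[Si](C)(C)C)C(S(=O)c2ccccc2)CC1 | intermediate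
13 | [2-(3,5-dibromo-2-methoxyphenoxy)-1,3-dimethoxycyclohexa-2,5-dien-1-yl]oxy-trimethylsilane (racemic, not isolated) | COC1=C(Oc2cc(Br)cc(Br)c2OC)C(OC)(O[Si](C)(C)C)C=CC1 | intermediate
14 | 2-(3,5-dibromo-2-methoxyphenoxy)-3-methoxycyclohexa-2,5-dien-1-one (not isolated) | COC1=C(Oc2cc(Br)cc(Br)c2OC)C(=O)C=CC1 | intermediate
15 | 2-(3,5-dibromo-2-methoxyphenoxy)-3-methoxyphenol | COc1cccc(O)c1Oc1cc(Br)cc(Br)c1OC | intermediate
16 | 4,6-dibromo-2-(3,5-dibromo-2-methoxyphenoxy)-3-methoxyphenol | COc1c(Br)cc(Br)cc1Oc1c(O)c(Br)cc(Br)c1OC | target

**Step count**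

Total steps: 7. Longest linear sequence: 7 steps (from 1 to 16).

**Steps most likely to fail**

Step 6 (key step). The tetrasubstituted diene may add the weak dienophile too slowly, so that protodesilylation of the ketene acetal by the sulfenic acid and water released during the reaction outpaces ring formation. Aromatisation could also proceed by loss of silanol instead of methanol, which would erase the OH/OMe differentiation. The fallback abandons the benzannulation and sets out from phenol 4. Nucleophilic aromatic substitution on 2-fluoro-3-methoxybenzaldehyde (COc1cccc(C=O)c1F; K2CO3, DMAc, 120 °C) should give 2-(3,5-dibromo-2-methoxyphenoxy)-3-methoxybenzaldehyde F1. Baeyer–Villiger oxidation (mCPBA, CH2Cl2) should convert it to 2-(3,5-dibromo-2-methoxyphenoxy)-3-methoxyphenyl formate F2, and methanolysis (K2CO3 cat., MeOH) returns to the route at 15.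

Step 5. The amide base may deprotonate ring A at the C–H between the two bromines, followed by halogen migration, or the ketene acetal may hydrolyse during isolation. The fallback avoids strong base and sets out from β-keto ester 6. Soft enolisation with TMSOTf/Et3N (2.2 equiv each, Et2O, 0 °C) should give the bis-silyl diene (1E)-2-(3,5-dibromo-2-methoxyphenoxy)-1-methoxy-1,3-bis(trimethylsilyloxy)buta-1,3-diene F3. Cycloaddition with 11 and acidic work-up as in step 6 should give the symmetrical 2-(3,5-dibromo-2-methoxyphenoxy)benzene-1,3-diol F4. Mono-O-methylation (MeI, 1 equiv, K2CO3, acetone, with recycling of unreacted diol) returns to the route at 15.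

Step 4. Elimination of methanol from the ketal may be incomplete, or the acid may induce cyclodehydration onto ring A. The fallback sets out from 6 and replaces the acid-mediated sequence by base-mediated O-methylation of the enolate with the hard electrophile dimethyl sulfate (K2CO3, DMF, rt), which should give 8 directly. It makes no new compound and returns to the route at 8.

**Further compounds**

F1 | step 6 | 2-(3,5-dibromo-2-methoxyphenoxy)-3-methoxybenzaldehyde | COc1cccc(C=O)c1Oc1cc(Br)cc(Br)c1OC
F2 | step 6 | 2-(3,5-dibromo-2-methoxyphenoxy)-3-methoxyphenyl formate | COc1cccc(OC=O)c1Oc1cc(Br)cc(Br)c1OC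
F3 | step 5 | (1E)-2-(3,5-dibromo-2-methoxyphenoxy)-1-methoxy-1,3-bis(trimethylsilyloxy)buta-1,3-diene | C=C(O[Si](C)(C)C)/C(Oc1cc(Br)cc(Br)c1OC)=C(/OC)O[Si](C)(C)C
F4 | step 5 | 2-(3,5-dibromo-2-methoxyphenoxy)benzene-1,3-diol | Oc1cccc(O)c1Oc1cc(Br)cc(Br)c1OC
F0 | step 4 | none | none
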